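The reading that answered you was 30.4 % of D left in alpha at 8.00 min. You asked for a quick number on elm and guessed that a flask with D and Z at equal charge finishes within 12 min. I did not think so, and here is why.

| flask | D | Z | G | remark | time |
|---|---|---|---|---|---|
| eta | 0.010 M | 0.0053 M | 10 mM | run made earlier |  |
| alpha | 0.010 M | 0.012 M | 10 mM | run made earlier |  |
| beta | 0.010 M | 0.024 M | 10 mM | run made earlier |  |
| birch | 0.010 M | 0.00500 M | 10.0 mM |  | 12 min |
| cedar | 0.010 M | 0.0250 M | 10.0 mM |  | 12 min |
| elm | 0.010 M | 0.0100 M | 10.0 mM |  | 12 min |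

| run | time / min | E / % | X / % | D / % |
|---|---|---|---|---|
| eta | 0.667 | 6.3 | 0 | 93.2 |
| eta | 1.33 | 12.0 | 0.3 | 87.8 |
| eta | 2.50 | 19.0 | 0.1 | 79.9 |
| eta | 4.00 | 26.2 | 0 | 73.5 |
| eta | 8.00 | 38.0 | 0 | 61.6 |
| alpha | 0.833 | 17.4 | 0.3 | 82.5 |
| alpha | 2.00 | 34.8 | 0 | 64.8 |
| alpha | 4.00 | 50.9 | 0 | 47.4 |
| alpha | 6.00 | 62.0 | 0 | 38.4 |
| alpha | 8.00 | 67.3 | 1.3 | 30.4 |
| beta | 0.667 | 27.3 | 0 | 72.9 |
| beta | 1.33 | 44.4 | 0.3 | 55.2 |
| beta | 2.50 | 62.1 | 0 | 35.6 |
| beta | 4.00 | 75.1 | 0.4 | 20.5 |
| beta | 8.00 | 84.4 | 0.5 | 5.8 |

(readings scatter by 0.5 percentage points)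

- which of these holds the largest part of the D at the end of birch (E / J / D / X)
- which of these holds the largest part of the D at the end of cedar (E / J / D / X)
- which of these holds the largest part of the D at the end of elm (E / J / D / X)
- amount of E at the end of elm, in percent of the D charged

In alpha at that time, E, X and D still summed to 99.0 %, so I treated each D lost as one Z lost and the first exchange, D + Z, as a plain second-order step. Then the logarithm of the Z fraction over the D fraction grows in step with time, with a slope of k times the difference of the charges. That reading gave k = 0.337 M⁻¹ s⁻¹.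

Elm charged D and Z at 0.0100 M each, so in this reckoning cD and cZ fall together. For equal charges, with each Z taken by the first exchange, I reckoned with the meeting number θ, k times the common charge times the time, and the fraction of D left is then one over one plus θ. For elm, θ = 2.42, so I expected D near 29.2 %. That estimate had 70.8 % of the D turned over. Beta, with its larger charge of Z, had readings at 8.00 min that were short by 9.30 %, so I put E in elm somewhat under that figure.

The forecast called the first step “first order in each reactant and essentially irreversible” and named D for birch, E for cedar and E for elm, with E in elm at 68 %.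

Elm ended with D at 29.2 % and E at 68.0 %. Birch stayed with D at 58.6 %, and cedar went to E at 83.0 %.

    X ⇌ L (K = 22.0, k = 0.00660 s⁻¹)
    D + Z → G + E (k = 0.350 M⁻¹ s⁻¹)
    E + Z → G + J (k = 0.0190 M⁻¹ s⁻¹)
    J + Z → G + X (k = 0.130 M⁻¹ s⁻¹)
    J → Q (k = 0.00420 s⁻¹)

Elm's E stayed close to what θ released, and the main reason is the gap between the constants of the Z-consuming steps, a selectivity factor of 18.4 for the first exchange over the second. With that gap removed, elm gave E at 36.7 % against 68.0 %. Carried on to 30 min in the same flask, θ becomes 6.05 and gives D at 14.2 %. The flask held D at 15.8 %, with Z down at 10 % of its charge.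

The runs were computed with made-up constants; the scatter is artificial.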